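**Retrosynthetic overview**
- The C3–CH(CH3) bond is cut by a Zweifel coupling: a ring A 3-lithio-2H-chromene (from the 3-bromochromene, OH and acetyl masked as silyl ether and silyl enol ether) plus the (R)-1-arylethyl pinacol boronate of ring B. The bond forms by a stereoretentive 1,2-shift of the benzylic carbon from boron to C3.
- The (R)-boronate comes from the (R)-carbamate by lithiation/HBpin (1,2-hydride shift), and that from CBS reduction of 6-acetyl-5,7-dimethoxy-2,2-dimethylchromene.
- Both chromenes come from one phenol, 2,4-dihydroxy-6-methoxyacetophenone: with 3-methylbut-2-enal (ring B unit, then O-methylation) or with 2-bromo-3-methylbut-2-enal (ring A unit, a new bromo-chromenylation).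
- The phenol comes from 2-hydroxy-6-methoxyacetophenone (C–H borylation/oxidation), made by I2/MeOH aromatisation of 2-acetylcyclohexane-1,3-dione (cyclohexane-1,3-dione + acetyl chloride).
- Ring order: benzene ring (aromatisation), then the pyran of the ring B unit and the pyran of the ring A unit (oxa-6π closures), then union of the two bicycles.

Assumption: the stereocentre is (S) (CIP order aryl > chromen-3-yl > CH3 > H); any regioisomeric chromene from the annulations is removed by chromatography.

**Route**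

Step 1
Reactants: 1 cyclohexane-1,3-dione; 2 acetyl chloride
Product: 4 2-acetylcyclohexane-1,3-dione, via enol acetate 3 (not isolated)
Conditions: Et3N, CH2Cl2, 0 °C; then DMAP (20 mol %), rt
Reagents that add atoms: none
Why: O-acetylation of the enolised dione gives enol acetate 3, and DMAP-mediated O-to-C acyl transfer (1,3-acyl migration through the acylpyridinium/enolate pair) delivers the chelated triketone as the thermodynamic product.

Step 2
Reactants: 4 2-acetylcyclohexane-1,3-dione
Product: 6 1-(2-hydroxy-6-methoxyphenyl)ethan-1-one, via methyl enol ether 5 (not isolated)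
Conditions: I2 (2 equiv), MeOH, reflux
Reagents that add atoms: methanol, CO
Why: Iodine first promotes enol etherification to 5 and then oxidises it (α-iodination, loss of HI, tautomerisation), the I2/MeOH oxidative aromatisation of 2-acylcyclohexane-1,3-diones to 2-acylresorcinol monomethyl ethers.

Step 3
Reactants: 6 1-(2-hydroxy-6-methoxyphenyl)ethan-1-one
Product: 8 1-(2,4-dihydroxy-6-methoxyphenyl)ethan-1-one, via aryl boronate 7 (not isolated)
Conditions: B2pin2, [Ir(OMe)(cod)]2 (1.5 mol %), dtbpy (3 mol %), THF, 80 °C; then Oxone (2KHSO5·KHSO4·K2SO4), acetone/H2O, 0 °C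
Reagents that add atoms: potassium peroxymonosulfate (KHSO5, active component of Oxone), [K+].[O-]S(=O)(=O)OO
Why: Sterically governed iridium-catalysed C–H borylation (Ishiyama–Miyaura–Hartwig) takes the only C–H without an ortho substituent (C4, para to acetyl), and peroxymonosulfate oxidation of the C–B bond in the same pot gives the phenol, any O–Bpin at the chelated OH being hydrolysed on work-up.

Step 4
Reactants: 8 1-(2,4-dihydroxy-6-methoxyphenyl)ethan-1-one; 9 3-methylbut-2-enal
Product: 11 1-(5-hydroxy-7-methoxy-2,2-dimethyl-2H-chromen-6-yl)ethan-1-one, via o-quinone methide 10 (not isolated)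
Conditions: Ca(OH)2, MeOH, rt
Reagents that add atoms: none
Why: Chromenylation by calcium phenoxide aldol-type C-alkylation at C3 (between the two hydroxyls), dehydration to o-quinone methide 10 and oxa-6π electrocyclisation onto the free para oxygen (the chelated ortho-OH does not close); a 7-hydroxy-5-methoxy regioisomer from attack at C5 would converge on the same product in step 5.

Step 5
Reactants: 11 1-(5-hydroxy-7-methoxy-2,2-dimethyl-2H-chromen-6-yl)ethan-1-one
Product: 12 1-(5,7-dimethoxy-2,2-dimethyl-2H-chromen-6-yl)ethan-1-one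
Conditions: MeI, K2CO3, DMF, 50 °C
Reagents that add atoms: iodomethane, CI
Why: Williamson O-methylation of the hydrogen-bonded phenol under forcing carbonate/DMF conditions.

Step 6
Reactants: 12 1-(5,7-dimethoxy-2,2-dimethyl-2H-chromen-6-yl)ethan-1-one
Product: 13 (1R)-1-(5,7-dimethoxy-2,2-dimethyl-2H-chromen-6-yl)ethan-1-ol
Conditions: (S)-Me-CBS (20 mol %), catecholborane, toluene, −78 → −20 °C
Reagents that add atoms: none
Why: Corey–Bakshi–Shibata reduction, in which the (S)-oxazaborolidine delivers hydride to the face that gives the (R)-carbinol with aryl as the large group, and catecholborane is chosen because it does not hydroborate the chromene double bond at low temperature.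

Step 7
Reactants: 13 (1R)-1-(5,7-dimethoxy-2,2-dimethyl-2H-chromen-6-yl)ethan-1-ol
Product: 14 (1R)-1-(5,7-dimethoxy-2,2-dimethyl-2H-chromen-6-yl)ethyl N,N-di(propan-2-yl)carbamate
Conditions: NaH, THF, 0 °C; then iPr2NCOCl, 0 → 50 °C
Reagents that add atoms: N,N-di(propan-2-yl)carbamoyl chloride, CC(C)N(C(C)C)C(Cl)=O
Why: Carbamoylation of the sodium alkoxide under strictly basic conditions breaks no bond at the stereocentre (R retained) and avoids ionising the very electron-rich benzylic C–O bond.

Step 8
Reactants: 14 (1R)-1-(5,7-dimethoxy-2,2-dimethyl-2H-chromen-6-yl)ethyl N,N-di(propan-2-yl)carbamate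
Product: 17 2-[(1R)-1-(5,7-dimethoxy-2,2-dimethyl-2H-chromen-6-yl)ethyl]-4,4,5,5-tetramethyl-1,3,2-dioxaborolane, via lithiated carbamate 15 (not isolated), via borohydride ate complex 16 (not isolated)
Conditions: s-BuLi, Et2O, −78 °C; then HBpin, −78 °C → rt
Reagents that add atoms: pinacolborane, CC1(C)OBOC1(C)C
Why: Lithiation–borylation, in which carbamate-directed benzylic deprotonation and capture of HBpin both occur with retention and the 1,2-hydride shift from boron to carbon expels the carbamate with inversion, so boron ends where oxygen was and the (R)-boronate results.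

Step 9
Reactants: 9 3-methylbut-2-enal
Product: 19 2-bromo-3-methylbut-2-enal, via dibromoaldehyde 18 (not isolated)
Conditions: Br2, CH2Cl2, −20 °C; then Et3N, 0 °C → rt
Reagents that add atoms: bromine, BrBr
Why: Electrophilic addition of Br2 to the enal followed by E1cB loss of HBr from 18 (the acidic α-hydrogen and the tertiary β-bromide leave) gives the α-bromoenal.

Step 10
Reactants: 8 1-(2,4-dihydroxy-6-methoxyphenyl)ethan-1-one; 19 2-bromo-3-methylbut-2-enal
Product: 21 1-(3-bromo-5-hydroxy-7-methoxy-2,2-dimethyl-2H-chromen-6-yl)ethan-1-one, via bromo-o-quinone methide 20 (not isolated)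
Conditions: Ca(OH)2, MeOH, rt → 40 °C
Reagents that add atoms: none
Why: Proposed new method: bromo-chromenylation, in which an α-bromoenal replaces the usual enal in the calcium phenoxide aldol/dehydration/oxa-6π sequence, so that the bromine, which stays on an sp2 carbon throughout and is therefore not lost by substitution or elimination, is carried through o-quinone methide 20 to C3 of the new pyran ring, with regiochemistry set as in step 4; the closest known reaction is the Ca(OH)2- or pyridine-mediated chromenylation of 2,4-dihydroxyacetophenones with 3-methylbut-2-enal.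

Step 11
Reactants: 21 1-(3-bromo-5-hydroxy-7-methoxy-2,2-dimethyl-2H-chromen-6-yl)ethan-1-one
Product: 22 3-bromo-5-[(tert-butyldimethylsilyl)oxy]-6-{1-[(tert-butyldimethylsilyl)oxy]ethenyl}-7-methoxy-2,2-dimethyl-2H-chromene
Conditions: TBSOTf (2.5 equiv), Et3N, CH2Cl2, 0 °C → rt
Reagents that add atoms: tert-butyldimethylsilyl trifluoromethanesulfonate, CC(C)(C)[Si](C)(C)OS(=O)(=O)C(F)(F)F
Why: Silyl triflate/amine silylation converts the phenol into its TBS ether and the methyl ketone into its TBS enol ether in one operation, removing the acidic O–H and the electrophilic C=O before the organolithium step.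

Step 12
Reactants: 22 3-bromo-5-[(tert-butyldimethylsilyl)oxy]-6-{1-[(tert-butyldimethylsilyl)oxy]ethenyl}-7-methoxy-2,2-dimethyl-2H-chromene; 17 2-[(1R)-1-(5,7-dimethoxy-2,2-dimethyl-2H-chromen-6-yl)ethyl]-4,4,5,5-tetramethyl-1,3,2-dioxaborolane
Product: 27 1-{3-[(1S)-1-(5,7-dimethoxy-2,2-dimethyl-2H-chromen-6-yl)ethyl]-5-hydroxy-7-methoxy-2,2-dimethyl-2H-chromen-6-yl}ethan-1-one, via alkenyllithium 23 (not isolated), via boronate complex 24 (not isolated), via iodoboronate 25 (not isolated), via bis-silyl ether 26 (not isolated)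
Conditions: t-BuLi (2 equiv), THF, −78 °C; 17, −78 → 0 °C; I2, MeOH, −78 °C; NaOMe, MeOH, −78 °C → rt; then TBAF, THF, 0 °C
Reagents that add atoms: none
Why: Zweifel olefination, in which bromine–lithium exchange gives alkenyllithium 23 that adds to the boronate to form ate complex 24, iodine attacks the benzylic alkene carbon C4 and triggers the 1,2-shift of the chiral 1-arylethyl group from boron to C3 with retention (this places the (S) centre in the final skeleton), methoxide-induced loss of boron and iodide (E1-like through the oxygen-stabilised C4 cation, so the ring imposes no anti-periplanar demand) restores C3=C4, and fluoride removes both silyl groups.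

**Compound list**
1 | cyclohexane-1,3-dione | O=C1CCCC(=O)C1 | starting material
2 | acetyl chloride | CC(Cl)=O | starting material
3 | 3-oxocyclohex-1-en-1-yl acetate (enol acetate, not isolated) | CC(=O)OC1=CC(=O)CCC1 | intermediate
4 | 2-acetylcyclohexane-1,3-dione (drawn as its enol) | CC(=O)C1=C(O)CCCC1=O | intermediate
5 | 2-acetyl-3-methoxycyclohex-2-en-1-one (not isolated) | CC(=O)C1=C(OC)CCCC1=O | intermediate
6 | 1-(2-hydroxy-6-methoxyphenyl)ethan-1-one | CC(=O)c1c(O)cccc1OC | intermediate
7 | 1-[2-hydroxy-6-methoxy-4-(4,4,5,5-tetramethyl-1,3,2-dioxaborolan-2-yl)phenyl]ethan-1-one (not isolated) | CC(=O)c1c(O)cc(cc1OC)B1OC(C)(C)C(C)(C)O1 | intermediate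
8 | 1-(2,4-dihydroxy-6-methoxyphenyl)ethan-1-one | CC(=O)c1c(O)cc(O)cc1OC | intermediate
9 | 3-methylbut-2-enal | CC(C)=CC=O | starting material
10 | 4-acetyl-5-hydroxy-3-methoxy-6-(3-methylbut-2-en-1-ylidene)cyclohexa-2,4-dien-1-one (o-quinone methide, not isolated) | CC(=O)C1=C(O)C(=CC=C(C)C)C(=O)C=C1OC | intermediate
11 | 1-(5-hydroxy-7-methoxy-2,2-dimethyl-2H-chromen-6-yl)ethan-1-one | CC(=O)c1c(O)c2C=CC(C)(C)Oc2cc1OC | intermediate
12 | 1-(5,7-dimethoxy-2,2-dimethyl-2H-chromen-6-yl)ethan-1-one | CC(=O)c1c(OC)c2C=CC(C)(C)Oc2cc1OC | intermediate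
13 | (1R)-1-(5,7-dimethoxy-2,2-dimethyl-2H-chromen-6-yl)ethan-1-ol | C[C@@H](O)c1c(OC)c2C=CC(C)(C)Oc2cc1OC | intermediate
14 | (1R)-1-(5,7-dimethoxy-2,2-dimethyl-2H-chromen-6-yl)ethyl N,N-di(propan-2-yl)carbamate | C[C@@H](OC(=O)N(C(C)C)C(C)C)c1c(OC)c2C=CC(C)(C)Oc2cc1OC | intermediate
15 | 1-(5,7-dimethoxy-2,2-dimethyl-2H-chromen-6-yl)-1-lithioethyl N,N-di(propan-2-yl)carbamate (configuration retained, not isolated) | C[C@@]([Li])(OC(=O)N(C(C)C)C(C)C)c1c(OC)c2C=CC(C)(C)Oc2cc1OC | intermediate
16 | lithium hydrido(pinacolato)[1-(carbamoyloxy)-1-(5,7-dimethoxy-2,2-dimethyl-2H-chromen-6-yl)ethyl]borate (not isolated) | [Li+].C[C@@]([BH-]1OC(C)(C)C(C)(C)O1)(OC(=O)N(C(C)C)C(C)C)c1c(OC)c2C=CC(C)(C)Oc2cc1OC | intermediate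
17 | 2-[(1R)-1-(5,7-dimethoxy-2,2-dimethyl-2H-chromen-6-yl)ethyl]-4,4,5,5-tetramethyl-1,3,2-dioxaborolane | C[C@@H](B1OC(C)(C)C(C)(C)O1)c1c(OC)c2C=CC(C)(C)Oc2cc1OC | intermediate
18 | 2,3-dibromo-3-methylbutanal (not isolated) | CC(C)(Br)C(Br)C=O | intermediate
19 | 2-bromo-3-methylbut-2-enal | CC(C)=C(Br)C=O | intermediate
20 | 4-acetyl-6-(2-bromo-3-methylbut-2-en-1-ylidene)-5-hydroxy-3-methoxycyclohexa-2,4-dien-1-one (not isolated) | CC(=O)C1=C(O)C(=CC(Br)=C(C)C)C(=O)C=C1OC | intermediate
21 | 1-(3-bromo-5-hydroxy-7-methoxy-2,2-dimethyl-2H-chromen-6-yl)ethan-1-one | CC(=O)c1c(O)c2C=C(Br)C(C)(C)Oc2cc1OC | intermediate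
22 | 3-bromo-5-[(tert-butyldimethylsilyl)oxy]-6-{1-[(tert-butyldimethylsilyl)oxy]ethenyl}-7-methoxy-2,2-dimethyl-2H-chromene | C=C(O[Si](C)(C)C(C)(C)C)c1c(O[Si](C)(C)C(C)(C)C)c2C=C(Br)C(C)(C)Oc2cc1OC | intermediate
23 | 3-lithio analogue of 22 (alkenyllithium, not isolated) | C=C(O[Si](C)(C)C(C)(C)C)c1c(O[Si](C)(C)C(C)(C)C)c2C=C([Li])C(C)(C)Oc2cc1OC | intermediate
24 | lithium (chromen-3-yl)[(1R)-1-(5,7-dimethoxy-2,2-dimethyl-2H-chromen-6-yl)ethyl](pinacolato)borate (not isolated) | [Li+].C=C(O[Si](C)(C)C(C)(C)C)c1c(O[Si](C)(C)C(C)(C)C)c2C=C(C(C)(C)Oc2cc1OC)[B-]1(OC(C)(C)C(C)(C)O1)[C@H](C)c1c(OC)c3C=CC(C)(C)Oc3cc1OC | intermediate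
25 | 4-iodo-3-(pinacolboryl)-3-[(1S)-1-(5,7-dimethoxy-2,2-dimethyl-2H-chromen-6-yl)ethyl]chroman carrying the two silyl ethers (C3/C4 diastereomer mixture, not isolated) | C=C(O[Si](C)(C)C(C)(C)C)c1c(O[Si](C)(C)C(C)(C)C)c2C(I)C(B3OC(C)(C)C(C)(C)O3)([C@H](C)c3c(OC)c4C=CC(C)(C)Oc4cc3OC)C(C)(C)Oc2cc1OC | intermediate
26 | 5-[(tert-butyldimethylsilyl)oxy]-6-{1-[(tert-butyldimethylsilyl)oxy]ethenyl}-3-[(1S)-1-(5,7-dimethoxy-2,2-dimethyl-2H-chromen-6-yl)ethyl]-7-methoxy-2,2-dimethyl-2H-chromene (not isolated) | C=C(O[Si](C)(C)C(C)(C)C)c1c(O[Si](C)(C)C(C)(C)C)c2C=C([C@H](C)c3c(OC)c4C=CC(C)(C)Oc4cc3OC)C(C)(C)Oc2cc1OC | intermediate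
27 | 1-{3-[(1S)-1-(5,7-dimethoxy-2,2-dimethyl-2H-chromen-6-yl)ethyl]-5-hydroxy-7-methoxy-2,2-dimethyl-2H-chromen-6-yl}ethan-1-one | COc1cc2c(c(O)c1C(C)=O)C=C([C@H](C)c1c(OC)cc3c(c1OC)C=CC(C)(C)O3)C(C)(C)O2 | target

**Totals and risks**

Total step count: 12. Longest linear sequence: 9 (steps 1, 2, 3, 4, 5, 6, 7, 8, 12).

Three steps most likely to fail:

Step 10, the proposed new bromo-chromenylation. The risks are sluggish aldol addition of the hindered α-bromoenal, loss of bromide to methoxide, and some C5 regioisomer. The fallback uses known chemistry and sets out from chromene 11. NBS in DMSO/H2O at 0 °C adds bromine at C3 and water at the benzylic C4 to give trans-1-(3-bromo-4,5-dihydroxy-7-methoxy-2,2-dimethyl-3,4-dihydro-2H-chromen-6-yl)ethan-1-one F1. Catalytic p-TsOH in toluene at 80 °C then dehydrates it (benzylic ionisation, loss of the C3 hydrogen) to bromide 21, where the route is rejoined; steps 9 and 10 are then not needed.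

Step 8, lithiation–borylation of carbamate 14. The risks are ionisation or elimination of the very electron-rich benzylic carbamate and competing ring lithiation at C8. The fallback sets out from ketone 12. NaBH4 in MeOH gives racemic 1-(5,7-dimethoxy-2,2-dimethyl-2H-chromen-6-yl)ethan-1-ol F2, and MsCl/Et3N at 0 °C eliminates it to 6-ethenyl-5,7-dimethoxy-2,2-dimethyl-2H-chromene F3. Copper hydride-catalysed Markovnikov hydroboration (CuCl, NaOtBu, DTBM-SEGPHOS, HBpin, toluene, rt) then returns to boronate 17. The ligand antipode that gives the (R)-boronate has to be identified by chiral HPLC; I have not assigned it. This replaces stereospecific transfer from the carbinol by catalyst-controlled creation of the C–B stereocentre and makes steps 6 and 7 unnecessary.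

Step 12, the Zweifel coupling. The risks are slow ate-complex formation between two hindered partners, iododeboronation instead of migration, and ring opening of the β-aryloxy alkenyllithium. The fallback sets out from boronate 17 and unprotected bromide 21 (step 11 skipped). They are joined by a palladium-catalysed, Ag2O-promoted Suzuki–Miyaura coupling of the secondary benzylic boronate, which proceeds with retention (Pd2(dba)3, PPh3, Ag2O, DME, 85 °C). Ketone and phenol tolerate these conditions and the coupling gives 27 directly, so no new compound is made (F0).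

**Further compounds**
F1 | step 10 | trans-1-(3-bromo-4,5-dihydroxy-7-methoxy-2,2-dimethyl-3,4-dihydro-2H-chromen-6-yl)ethan-1-one (racemic, relative configuration shown) | CC(=O)c1c(O)c2[C@@H](O)[C@H](Br)C(C)(C)Oc2cc1OC
F2 | step 8 | racemic 1-(5,7-dimethoxy-2,2-dimethyl-2H-chromen-6-yl)ethan-1-ol | CC(O)c1c(OC)c2C=CC(C)(C)Oc2cc1OC
F3 | step 8 | 6-ethenyl-5,7-dimethoxy-2,2-dimethyl-2H-chromene | C=Cc1c(OC)c2C=CC(C)(C)Oc2cc1OC
F0 | step 12 | none | none
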